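## Structural features

Absinthin is the head-to-head [4+2] dimer of a guaianolide, built on a norbornene (C2=C3, bridgeheads C4 and C23, one-carbon bridge C24, saturated bridge C5–C6) that carries an endo-fused cyclopentene (C5, C6, C7=C9, C22). Seven-membered ring A (C9, C10, C16, C17, C18, C19, C22) is fused to the cyclopentene at C9–C22, and seven-membered ring B (C23, C24, C25, C28, C29, C30, C36) is fused to the norbornene at C23–C24. Each seven-membered ring bears a tertiary methyl carbinol (C19, C25) and a trans-fused α-methyl-γ-lactone (lactone A: C10, O11, C12, C14, C16; lactone B: C36, O35, C33, C31, C30). There are fourteen stereocentres: C4, C5, C6 and quaternary C23 around the norbornane, the pairs C22/C19 and C24/C25, and the triads C10–C16–C14 and C36–C30–C31, which have the same sense in both halves. The C25 hydroxyl sits over the strained C2=C3 alkene and forms an ether under acid; both tertiary carbinols dehydrate easily; the norbornene can cyclorevert on heating; C14 and C31 are epimerizable. The real difficulty is quaternary C23 with its neopentyl carbinol C36, whose hydrogen points into the pocket under the C1 methyl group, together with building two lactone triads without doubling the step count. The key step uses the fact that the two triads are one repeated array and that in a C10/C36 diketone C16 and C30 are the only enolizable α-carbons (C9 is sp2, C23 is quaternary), so that one bis-enolate can be alkylated at both ends by a lactate-derived electrophile that brings C14 and C31 with their configuration.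

## Logic of the disconnections

21 to 20: only the two O–Si bonds on O21 and O27 are cut. The tertiary hydroxyls, above all the one over C2=C3, stay masked through every electrophilic step. The forward step must be a neutral fluoride cleavage that leaves the lactones alone.

20 to 18: the ring bonds O11–C10 and O35–C36 are cut, not the acyl C–O bonds. In 20 the hydrogens H10 and H36 lie on the hindered faces, where a hydride reagent cannot be delivered, whereas oxygen can enter from the open faces. A reduction that comes in anti to each arm leaves the hydroxyl cis to the arm, so closure with retention would give cis-lactones. The forward step must therefore close both rings with inversion at carbinols that are cis to their arms. Two rings are removed at once.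

18 to 17: the C10–H and C36–H bonds are cut, returning both carbinols to ketones. The forward step needs 1,2-selectivity at the enone and hydride attack on the exposed faces.

17 to 13 and two molecules of 15: the bonds C14–C16 and C30–C31 are cut. This removes four stereocentres and six carbons in one operation and leaves a diketone whose two enolizable positions are unambiguous. The forward step must be an SN2 alkylation with inversion at the lactate carbon, followed by equilibration of C16 and C30.

15 to 14: the O–S bond is cut; sulfonylation does not touch the stereocentre.

13 to 12: the two O–Si bonds are cut. Silylation is placed after the cycloaddition so that the monomer reacts as the free carbinol.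

12 to two molecules of 11: the bonds C4–C5 and C6–C23 are cut (retro-Diels–Alder). The pentacycle falls into two identical bicyclic dienones and four stereocentres disappear. The forward step needs a single enantiomer of 11, head-to-head regiochemistry, endo geometry, and approach anti to C19 and C25 on both partners.

11 to 9: the C5=C6 π bond is traded for a C5–O bond. The sensitive diene can then be released last and cold by a vinylogous elimination through the enone, and the C5 oxygen is the element that fixes absolute configuration earlier.

9 to 8 to 7: the O–Si bond at C5 and then the C19–C20 bond are cut. The forward methyl addition must choose the saturated C19 ketone over the conjugated C10 ketone and enter on the exo face.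

7 to 5: the C7=C9 alkene is hydrated back to a tertiary aldol and the two ketones are reconnected as a C10–C19 glycol bond. This turns the seven-membered ring into a cyclobutane-diol fused to two five-membered rings, the retron of an enone–alkene photocycloaddition.

5 to 4 to 3: the O–Si bonds of the glycol and then the C7–C8 bond are cut. The methyl group is introduced while C7 is still an isolated ketone, which avoids a β-diketone after ring opening.

3 to 1 and 2: the bonds C9–C10 and C19–C22 are cut ([2+2]). Both partners are simple five-membered rings; the forward step must add anti to the silyloxy group of 1.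

## Other disconnections considered

Alternative 1: The cut is C23–C24, the bond between the bridgehead and the one-carbon bridge. In the forward direction a metalated allylic nitrile carbon (C23) opens a side-chain epoxide at C24 held on C4 of a cyclohexene; this closes the norbornene and frees the C25 alkoxide, giving A1. In its favour, C23 becomes quaternary and C24/C25 are set in one stereospecific SN2 event whose outcome follows from the epoxide geometry. On this point the alternative is the better of the two, because the chosen plan sets C19 and C25 by reagent approach to a ketone (step 5). Against it here, the closure needs a boat-like alignment to form a strained bicyclo[2.2.1] system. The strong base must also coexist with lactone A, its acidic C14 hydrogen and the allylic C10–O bond. After A1, ring B and lactone B must still be built from a nitrile and a butenyl chain, which brings back the C36 problem on a one-directional basis. Mechanistically both plans rely on carbanion SN2 chemistry, but the chosen plan uses it twice in one flask on a symmetrical problem. In step count the alternative is clearly longer and linear.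

Alternative 2: The cut is C19–C22 plus C9–C10, taking ring A off the cyclopentene. In the forward direction a five-atom oxidopyrylium dipole bearing the future C20 methyl, released by base from its acetoxy precursor, adds across the C9=C22 bond of a norbornene-fused cyclopentenone to give A2. In its favour, two C–C bonds, the seven-membered ring and the oxygenated quaternary C19 are made in one cycloaddition with defined relative configuration. In bond-forming efficiency for ring A and in the certainty of the C19 configuration this alternative is the better. Against it here, the single bridging oxygen has to end up as two separate oxygens (the C19 hydroxyl and the lactone oxygen on C10). The C18 ketone and the C16=C17 alkene have to be removed, and the C7 ketone must become the methyl-bearing alkene. Regiochemistry and facial selectivity of the dipole on an unsymmetrical enone are open. The cycloaddition is also run late on a material that already carries lactone B, so ring B needs its own separate construction. The mechanism is a concerted cycloaddition, whereas the chosen plan uses enolate alkylation; the functional-group corrections after A2 outweigh the bonds gained.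

Alternative 3: The cut is C23–C36, joining the core to the ring B arm. In the forward direction a cyclic allylboronate (boron on C3, alkene C2=C23) adds through C23 to an aldehyde carbon (C36) of a side chain that already holds C30 and C31; the alkene moves to C2=C3 and the borate closes lactone B, giving A3. In its favour, quaternary C23 and the C36 carbinol arise together in a closed chair-like transition state, and lactone B arrives with its three stereocentres in place. This avoids the hindered-face problem at C36, the weakest stereochemical point of the chosen plan, and here the alternative is the better; in convergence it is the equal of the chosen plan. Against it here, a γ,γ-disubstituted allylboronate that must create a quaternary carbon reacts sluggishly. Double stereodifferentiation with the chiral aldehyde may be mismatched. After A3 the bridge bond C4–C24, the ring B bond C25–C28 and the C25 carbinol are still missing, with a silyl ether and a benzyl-type ether to handle. The chosen plan instead gets the whole carbon framework from one dimerization and both arms from one alkylation, so it is much shorter.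

Key step: step 11

Remark on the chemistry: atom labels C1–C36 are the heavy-atom positions of the target SMILES and are kept for all intermediates. Compound 1 and compound 14 are taken to be purchasable as single enantiomers. Compounds 13 and 17 are the diketone and its bis-alkylated product of the key step, with triethylsilyl ethers and tert-butyl esters as spectator groups.

## Route

Step 1
Reactants: 1 (S)-4-(tert-butyldimethylsilyloxy)cyclopent-2-en-1-one; 2 1,2-bis(trimethylsilyloxy)cyclopentene
Product: 3 cis-anti-cis 5-(tert-butyldimethylsilyloxy)-1,7-bis(trimethylsilyloxy)tricyclo[5.3.0.0^2,6]decan-3-one (C5 silyloxy group trans to the C6–C7 bond)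
Conditions: hν (λ > 350 nm, uranium-glass filter), 2 (4 equiv), CH2Cl2, −40 °C
Reagents that add atoms: none
Why: Enone–alkene [2+2] photocycloaddition; the electron-rich alkene should bond to the enone β-carbon on the face away from the C4 silyloxy group, which fixes the future C22/C24 centre, and the cyclobutane can only be cis-fused to the cyclopentanone. The configurations at the two siloxy carbons and at the ketone α-carbon are erased later.

Step 2
Reactants: 3 the photoadduct
Product: 4 5-(tert-butyldimethylsilyloxy)-3-methyl-1,7-bis(trimethylsilyloxy)tricyclo[5.3.0.0^2,6]decan-3-ol (methyl on the convex face)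
Conditions: MeMgBr (1.5 equiv), CeCl3 (1.6 equiv), THF, −78 °C
Reagents that add atoms: methylmagnesium bromide, C[Mg]Br
Why: Organocerium 1,2-addition to a ketone; the weakly basic reagent should avoid enolization and loss of the β-silyloxy group. Attack is expected on the convex face, but this centre is removed again in step 4.

Step 3
Reactants: 4 the tertiary alcohol
Product: 5 5-(tert-butyldimethylsilyloxy)-3-methyltricyclo[5.3.0.0^2,6]decane-1,3,7-triol
Conditions: K2CO3 (0.3 equiv), MeOH, 0 → 25 °C
Reagents that add atoms: none
Why: Base-catalysed methanolysis of the two trimethylsilyl ethers; the secondary tert-butyldimethylsilyl ether should stay, and with no carbonyl present no retro-aldol path is open.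

Step 4
Reactants: 5 the triol
Product: 7 (1S,8aS)-1-(tert-butyldimethylsilyloxy)-3-methyl-1,2,5,6,7,8a-hexahydroazulene-4,8-dione, via hydroxy diketone 6 (not isolated)
Conditions: Pb(OAc)4 (1.1 equiv), CH2Cl2, 0 °C; then camphorsulfonic acid (0.1 equiv), 25 °C
Reagents that add atoms: none
Why: Criegee glycol cleavage of the cis-cyclobutane-1,2-diol should open the four-membered ring to the cycloheptane-1,4-dione with release of strain, and the tertiary aldol at C7/C9 should then lose water under acid to the tetrasubstituted enone. The two ring ketones become different: C10 is a hindered conjugated ketone, C19 a saturated one. Acid is used because H22 is acidic and base could expel the β-silyloxy group.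

Step 5
Reactants: 7 the enedione
Product: 8 (1S,8S,8aS)-1-(tert-butyldimethylsilyloxy)-8-hydroxy-3,8-dimethyl-1,2,6,7,8,8a-hexahydroazulen-4(5H)-one
Conditions: MeMgBr (1.15 equiv), CeCl3 (1.3 equiv), THF, −78 °C
Reagents that add atoms: methylmagnesium bromide, C[Mg]Br
Why: Organocerium addition to a ketone; the saturated C19 carbonyl is more electrophilic than the conjugated C10 carbonyl next to a tetrasubstituted alkene, and the non-basic reagent should leave the acidic H22 alone. One face of C19 lies over the five-membered ring, so methyl should enter on the exo face, the side of H22, which leaves the hydroxyl cis to the C22–C5 bond as in the target.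

Step 6
Reactants: 8 the silyl ether
Product: 9 (1S,8S,8aS)-1,8-dihydroxy-3,8-dimethyl-1,2,6,7,8,8a-hexahydroazulen-4(5H)-one
Conditions: Bu4NF (1.3 equiv), AcOH (1.3 equiv), THF, 0 → 25 °C
Reagents that add atoms: none
Why: Fluoride cleavage of the secondary silyl ether; buffering with acetic acid keeps the medium from enolizing the enone.

Step 7
Reactants: 9 the diol
Product: 11 (8S,8aR)-8-hydroxy-3,8-dimethyl-6,7,8,8a-tetrahydroazulen-4(5H)-one, via mesylate 10 (not isolated)
Conditions: MsCl (1.15 equiv), Et3N (2.5 equiv), CH2Cl2, −30 °C; then DBU (1.5 equiv), −30 → 0 °C; cold work-up, used at once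
Reagents that add atoms: none
Why: The secondary hydroxyl is sulfonylated in preference to the tertiary one; vinylogous E1cB elimination follows, in which deprotonation at C6 (γ to the C10 carbonyl) expels the δ-mesylate and creates C5=C6. H22 is cis to the leaving group and not acidified, so the diene should form away from the stereocentre.

Step 8
Reactants: 11 the dienone (two molecules)
Product: 12 pentacyclic diol diketone: absinthin skeleton with C10 and C36 as ketones, C16 and C30 as CH2 and no lactone carbons, C19 and C25 free carbinols, configuration at C4, C5, C6, C19, C22, C23, C24 and C25 as in absinthin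
Conditions: neat (or 3 M in PhMe), 25 °C, dark, Ar, several days
Reagents that add atoms: none
Why: Diels–Alder dimerization of a 5-substituted cyclopentadiene; the first bond should join the two unsubstituted diene termini (C4–C5), which carry the largest frontier coefficients δ to the carbonyl and are the least hindered, and the second joins C23 to C6. Endo geometry and approach of each partner on the face of its ring-fusion hydrogen (anti to C19 and C25) set C4, C5, C6 and C23. A single enantiomer of 11 can only give the homochiral dimer.

Step 9
Reactants: 12 the diol diketone
Product: 13 bis(triethylsilyl) ether of 12 at O21 and O27 (precursor of the key step)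
Conditions: Et3SiOTf (2.6 equiv), 2,6-lutidine (5 equiv), CH2Cl2, −78 → 0 °C
Reagents that add atoms: triethylsilyl trifluoromethanesulfonate, CC[Si](CC)(CC)OS(=O)(=O)C(F)(F)F
Why: Silylation of hindered tertiary alcohols with a silyl triflate; with the hindered pyridine at low temperature the ketones should not be converted into enol ethers. Triethylsilyl is chosen over trimethylsilyl because it must survive steps 12 and 13.

Step 10
Reactants: 14 tert-butyl (S)-lactate
Product: 15 tert-butyl (S)-2-(trifluoromethylsulfonyloxy)propanoate
Conditions: Tf2O (1.05 equiv), 2,6-lutidine (1.1 equiv), CH2Cl2, −78 → 0 °C; filtered through silica in pentane, used at once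
Reagents that add atoms: trifluoromethanesulfonic anhydride, O=S(=O)(OS(=O)(=O)C(F)(F)F)C(F)(F)F
Why: O-sulfonylation of a secondary alcohol; no bond to the stereocentre is broken, so the S configuration is kept. The tert-butyl ester is chosen so that the hydroxy esters of step 12 cannot close prematurely and so that step 13 can shed the alkyl group as isobutene.

Step 11
Reactants: 13 the bis-silylated diketone; 15 the lactate triflate (two molecules)
Product: 17 diketone carrying both (S)-configured tert-butyl propanoate arms at C16 and C30 with C16 and C30 as in absinthin, via kinetic bis-epimer 16 (not isolated)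
Conditions: LiN(SiMe3)2 (2.1 equiv), THF, −78 °C; 15 (2.2 equiv), −78 → −40 °C; then DBU (1.0 equiv), THF, 25 → 50 °C
Reagents that add atoms: none
Why: LiN(SiMe3)2 removes H16 (kinetic α′-deprotonation of the C7=C9–C10 enone, giving the cross-conjugated dienolate) and H30 (the other flank of C36 is quaternary C23), so the dilithium bis-enolate has no regiochemical choice. Each enolate carbon then displaces triflate from 15 by SN2 at the lactate carbon, forming C14–C16 and C30–C31 with inversion, which makes C14 and C31 both S; the closest known reaction type is C-alkylation of ketone lithium enolates with α-triflyloxy esters. No ring is closed. The enolates are expected to be attacked on their exposed faces, which places the arms pseudo-axial (16); DBU then equilibrates C16 and C30 through the ketone enols to the pseudo-equatorial arrangement 17 that the lactones need (in ring B the other epimer presses the arm against the C26 methyl group). C14 and C31 should not be touched by the amidine, because an ester α-hydrogen is far less acidic than a ketone α-hydrogen. The step needs substitution to outrun elimination of the triflate and O-alkylation: the ester-activated secondary triflate reacts at −78 °C, the base is used in exact amount, and the bulky tert-butyl ester resists acyl attack. The triethylsilyl ethers keep the C19 and C25 oxygens from being alkylated and from adding across the ring to the ketones.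

Step 12
Reactants: 17 the bis-alkylated diketone
Product: 18 bis-carbinol with both hydroxyls cis to their arms (C10 and C36 epimeric to the lactone carbinols of absinthin)
Conditions: NaBH4 (4 equiv), CeCl3·7H2O (2.2 equiv), MeOH–THF (1:1), −40 → 0 °C
Reagents that add atoms: none
Why: Luche 1,2-reduction of both ketones; hydride should reach C10 from the convex face of the hydroazulene and C36 from the face remote from the C1 methyl group, because the opposite face of C36 is blocked by that methyl. Both approaches are anti to the pseudo-equatorial arms, so each hydroxyl ends cis to its arm. The tert-butyl esters should not close to cis-lactones under these conditions.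

Step 13
Reactants: 18 the bis-carbinol
Product: 20 absinthin bis(triethylsilyl) ether (both trans-lactones closed), via bis-triflate 19 (not isolated)
Conditions: Tf2O (2.4 equiv), 2,6-lutidine (6 equiv), CH2Cl2, −78 → 0 °C
Reagents that add atoms: none
Why: Both carbinols are activated as triflates; the carbonyl oxygen of each neighbouring ester displaces triflate from the rear (5-exo-tet, inversion at C10 and C36) and the tert-butyl group leaves as isobutene, the ester counterpart of the carbamate-to-oxazolidinone closure. Inversion puts O11 and O35 on the exposed faces and H10 and H36 on the hindered ones, which is the trans-lactone arrangement. At allylic C10 an ion-pair pathway would close on the same exposed face.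

Step 14
Reactants: 20 the bis-silyl ether
Product: 21 absinthin
Conditions: Bu4NF (3 equiv), AcOH (3 equiv), THF, 0 → 25 °C
Reagents that add atoms: none
Why: Fluoride cleavage of the two tertiary silyl ethers; the buffered, non-acidic medium should leave the lactones intact and avoid ether formation from O27 onto C2=C3.

## Compound list

1 | (S)-4-(tert-butyldimethylsilyloxy)cyclopent-2-en-1-one | O=C1C=C[C@@H](O[Si](C)(C)C(C)(C)C)C1 | starting material
2 | 1,2-bis(trimethylsilyloxy)cyclopentene | C[Si](C)(C)OC1=C(O[Si](C)(C)C)CCC1 | starting material
3 | cis-anti-cis 5-(tert-butyldimethylsilyloxy)-1,7-bis(trimethylsilyloxy)tricyclo[5.3.0.0^2,6]decan-3-one | O=C1C[C@H](O[Si](C)(C)C(C)(C)C)[C@@H]2[C@H]1[C@@]3(O[Si](C)(C)C)CCC[C@@]23O[Si](C)(C)C | intermediate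
4 | 5-(tert-butyldimethylsilyloxy)-3-methyl-1,7-bis(trimethylsilyloxy)tricyclo[5.3.0.0^2,6]decan-3-ol | C[C@]1(O)C[C@H](O[Si](C)(C)C(C)(C)C)[C@@H]2[C@H]1[C@@]3(O[Si](C)(C)C)CCC[C@@]23O[Si](C)(C)C | intermediate
5 | 5-(tert-butyldimethylsilyloxy)-3-methyltricyclo[5.3.0.0^2,6]decane-1,3,7-triol | C[C@]1(O)C[C@H](O[Si](C)(C)C(C)(C)C)[C@@H]2[C@H]1[C@@]3(O)CCC[C@@]23O | intermediate
6 | 1-(tert-butyldimethylsilyloxy)-3-hydroxy-3-methyloctahydroazulene-4,8-dione (tertiary aldol, not isolated) | C[C@]1(O)C[C@H](O[Si](C)(C)C(C)(C)C)[C@@H]2[C@H]1C(=O)CCCC2=O | intermediate
7 | (1S,8aS)-1-(tert-butyldimethylsilyloxy)-3-methyl-1,2,5,6,7,8a-hexahydroazulene-4,8-dione | CC1=C2C(=O)CCCC(=O)[C@@H]2[C@@H](O[Si](C)(C)C(C)(C)C)C1 | intermediate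
8 | (1S,8S,8aS)-1-(tert-butyldimethylsilyloxy)-8-hydroxy-3,8-dimethyl-1,2,6,7,8,8a-hexahydroazulen-4(5H)-one | CC1=C2C(=O)CCC[C@](C)(O)[C@@H]2[C@@H](O[Si](C)(C)C(C)(C)C)C1 | intermediate
9 | (1S,8S,8aS)-1,8-dihydroxy-3,8-dimethyl-1,2,6,7,8,8a-hexahydroazulen-4(5H)-one | CC1=C2C(=O)CCC[C@](C)(O)[C@@H]2[C@@H](O)C1 | intermediate
10 | 1-methanesulfonate of 9 (not isolated) | CC1=C2C(=O)CCC[C@](C)(O)[C@@H]2[C@@H](OS(C)(=O)=O)C1 | intermediate
11 | (8S,8aR)-8-hydroxy-3,8-dimethyl-6,7,8,8a-tetrahydroazulen-4(5H)-one | CC1=C2C(=O)CCC[C@](C)(O)[C@@H]2C=C1 | intermediate
12 | pentacyclic C10/C36 diketone with free C19 and C25 carbinols (Diels–Alder dimer of 11) | CC1=C[C@@H]2[C@H]3[C@H](C(C)=C4C(=O)CCC[C@](C)(O)[C@@H]43)[C@@]13[C@@H]2[C@@](C)(O)CCCC3=O | intermediate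
13 | pentacyclic C10/C36 diketone with both carbinols as triethylsilyl ethers | CC1=C[C@@H]2[C@H]3[C@H](C(C)=C4C(=O)CCC[C@](C)(O[Si](CC)(CC)CC)[C@@H]43)[C@@]13[C@@H]2[C@@](C)(O[Si](CC)(CC)CC)CCCC3=O | intermediate
14 | tert-butyl (S)-lactate | CC(C)(C)OC(=O)[C@H](C)O | starting material
15 | tert-butyl (S)-2-(trifluoromethylsulfonyloxy)propanoate | CC(C)(C)OC(=O)[C@H](C)OS(=O)(=O)C(F)(F)F | intermediate
16 | C16,C30-bis-epimer of 17 (kinetic alkylation product, not isolated) | CC1=C[C@@H]2[C@H]3[C@H](C(C)=C4C(=O)[C@@H]([C@H](C)C(=O)OC(C)(C)C)CC[C@](C)(O[Si](CC)(CC)CC)[C@@H]43)[C@@]13[C@@H]2[C@@](C)(O[Si](CC)(CC)CC)CC[C@H]([C@H](C)C(=O)OC(C)(C)C)C3=O | intermediate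
17 | diketone carrying both (S)-tert-butyl propanoate arms at C16 and C30, bis(triethylsilyl) ether | CC1=C[C@@H]2[C@H]3[C@H](C(C)=C4C(=O)[C@H]([C@H](C)C(=O)OC(C)(C)C)CC[C@](C)(O[Si](CC)(CC)CC)[C@@H]43)[C@@]13[C@@H]2[C@@](C)(O[Si](CC)(CC)CC)CC[C@@H]([C@H](C)C(=O)OC(C)(C)C)C3=O | intermediate
18 | bis-carbinol from 17, hydroxyls at C10 and C36 cis to the arms | CC1=C[C@@H]2[C@H]3[C@H](C(C)=C4[C@H](O)[C@H]([C@H](C)C(=O)OC(C)(C)C)CC[C@](C)(O[Si](CC)(CC)CC)[C@@H]43)[C@@]13[C@@H]2[C@@](C)(O[Si](CC)(CC)CC)CC[C@@H]([C@H](C)C(=O)OC(C)(C)C)[C@H]3O | intermediate
19 | C10,C36-bis(trifluoromethanesulfonate) of 18 (not isolated) | CC1=C[C@@H]2[C@H]3[C@H](C(C)=C4[C@H](OS(=O)(=O)C(F)(F)F)[C@H]([C@H](C)C(=O)OC(C)(C)C)CC[C@](C)(O[Si](CC)(CC)CC)[C@@H]43)[C@@]13[C@@H]2[C@@](C)(O[Si](CC)(CC)CC)CC[C@@H]([C@H](C)C(=O)OC(C)(C)C)[C@H]3OS(=O)(=O)C(F)(F)F | intermediate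
20 | absinthin bis(triethylsilyl) ether | CC1=C[C@@H]2[C@H]3[C@H](C(C)=C4[C@H]5OC(=O)[C@@H](C)[C@@H]5CC[C@](C)(O[Si](CC)(CC)CC)[C@@H]43)[C@@]13[C@@H]2[C@@](C)(O[Si](CC)(CC)CC)CC[C@H]1[C@H](C)C(=O)O[C@@H]13 | intermediate
21 | absinthin | CC1=C[C@@H]2[C@H]3[C@H](C(C)=C4[C@H]5OC(=O)[C@@H](C)[C@@H]5CC[C@](C)(O)[C@@H]43)[C@@]13[C@@H]2[C@@](C)(O)CC[C@H]1[C@H](C)C(=O)O[C@@H]13 | target

## Step count and least certain steps

Total: 14 steps. Longest linear sequence: 13 steps (steps 1–9 and 11–14); step 10 is a one-step side branch.

Step 11 (key step). The most likely failure is proton transfer from the acidic α-hydrogen of 15 to the enolates with loss of triflate, which would lead to an acrylate and unbranched conjugate adducts; the second alkylation at hindered C30 may also stall. The fallback sets out from 13 and comes back at 20. The same bis-enolate would be alkylated with tert-butyl bromoacetate, a primary halide without this elimination path, and equilibrated with DBU to the bis(tert-butyl acetate) diketone F1. NaBH4/CeCl3 should give the bis-carbinol F2, and Tf2O/2,6-lutidine should close both rings with inversion to the 14,31-bis-nor-methyl bis-lactone bis(triethylsilyl) ether F3. LiN(iPr)2 (2.2 equiv) and MeI at −78 °C should then methylate both lactone enolates on the face of H16 and H30, anti to the ring bonds at C16 and C30, and give 20.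

Step 8. The most likely failure is that sigmatropic hydrogen shifts around the cyclopentadiene move the double bonds and scramble C22 faster than the acceptor-substituted diene dimerizes. The fallback sets out from 11 and comes back at 12. Freshly made 11 would be reduced at −78 °C with NaBH4/CeCl3 to the dienol (4S,8S,8aR)-3,8-dimethyl-4,5,6,7,8,8a-hexahydroazulene-4,8-diol F4, an electron-richer diene of the natural type; either C4 epimer serves. Neat dimerization should give the pentacyclic tetraol F5, and oxidation of both secondary carbinols with Dess–Martin periodinane and NaHCO3 should return 12.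

Step 13. The most likely failure is ionization of the neopentyl C36 triflate with migration of a norbornane bond, or elimination toward C16 or C30, before the ester oxygen closes the ring. The fallback sets out from 18 and comes back at 20. The tert-butyl esters would be cleaved without protic acid (Me3SiOTf, 2,6-lutidine, CH2Cl2, 0 °C; the trimethylsilyl esters and any trimethylsilyl ethers formed on the C10 and C36 hydroxyls are hydrolysed on cold buffered aqueous work-up) to the bis-hydroxy diacid F6, which would be kept cold and used at once so that it does not close with retention. Mitsunobu lactonization (PPh3, diisopropyl azodicarboxylate, PhMe, 0 °C) should then activate the carbinols as oxyphosphonium ions and close both lactones with inversion to 20.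

Step 5. The most likely failure is competing addition to the conjugated C10 carbonyl, or poor facial selectivity at C19.

## Further compounds

F1 | step 11 | diketone carrying tert-butyl acetate arms at C16 and C30, bis(triethylsilyl) ether | CC1=C[C@@H]2[C@H]3[C@H](C(C)=C4C(=O)[C@H](CC(=O)OC(C)(C)C)CC[C@](C)(O[Si](CC)(CC)CC)[C@@H]43)[C@@]13[C@@H]2[C@@](C)(O[Si](CC)(CC)CC)CC[C@@H](CC(=O)OC(C)(C)C)C3=O
F2 | step 11 | bis-carbinol from F1, hydroxyls at C10 and C36 cis to the arms | CC1=C[C@@H]2[C@H]3[C@H](C(C)=C4[C@H](O)[C@H](CC(=O)OC(C)(C)C)CC[C@](C)(O[Si](CC)(CC)CC)[C@@H]43)[C@@]13[C@@H]2[C@@](C)(O[Si](CC)(CC)CC)CC[C@@H](CC(=O)OC(C)(C)C)[C@H]3O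
F3 | step 11 | 14,31-bis-nor-methyl absinthin bis(triethylsilyl) ether | CC1=C[C@@H]2[C@H]3[C@H](C(C)=C4[C@H]5OC(=O)C[C@@H]5CC[C@](C)(O[Si](CC)(CC)CC)[C@@H]43)[C@@]13[C@@H]2[C@@](C)(O[Si](CC)(CC)CC)CC[C@H]1CC(=O)O[C@@H]13
F4 | step 8 | (4S,8S,8aR)-3,8-dimethyl-4,5,6,7,8,8a-hexahydroazulene-4,8-diol | CC1=C2[C@@H](O)CCC[C@](C)(O)[C@@H]2C=C1
F5 | step 8 | pentacyclic tetraol (Diels–Alder dimer of F4; C10 and C36 carbinols in place of the ketones of 12) | CC1=C[C@@H]2[C@H]3[C@H](C(C)=C4[C@@H](O)CCC[C@](C)(O)[C@@H]43)[C@@]13[C@@H]2[C@@](C)(O)CCC[C@@H]3O
F6 | step 13 | bis-hydroxy diacid from 18 (both tert-butyl esters cleaved) | CC1=C[C@@H]2[C@H]3[C@H](C(C)=C4[C@H](O)[C@H]([C@H](C)C(O)=O)CC[C@](C)(O[Si](CC)(CC)CC)[C@@H]43)[C@@]13[C@@H]2[C@@](C)(O[Si](CC)(CC)CC)CC[C@@H]([C@H](C)C(O)=O)[C@H]3O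
A1 | alternative 1 | norbornene with C23 nitrile and C25 carbinol bearing a but-3-enyl chain, ring A and lactone A complete | CC1=C[C@@H]2[C@H]3[C@H](C(C)=C4[C@H]5OC(=O)[C@@H](C)[C@@H]5CC[C@](C)(O)[C@@H]43)[C@@]1(C#N)[C@@H]2[C@@](C)(O)CCC=C
A2 | alternative 2 | oxygen-bridged ring A cycloadduct (C7 and C18 ketones, C16=C17 alkene), ring B and lactone B complete | CC1=C[C@@H]2[C@H]3[C@H](C(=O)[C@@H]4[C@H]5C=CC(=O)[C@](C)(O5)[C@@H]43)[C@@]13[C@@H]2[C@@](C)(O)CC[C@H]1[C@H](C)C(=O)O[C@@H]13
A3 | alternative 3 | cyclohexene with quaternary C23 bearing lactone B and an acetonyl group, C4 silyl ether, ring A and lactone A complete | CC1=C[C@H](O[Si](C)(C)C(C)(C)C)[C@H]3[C@H](C(C)=C4[C@H]5OC(=O)[C@@H](C)[C@@H]5CC[C@](C)(O)[C@@H]43)[C@]1(CC(C)=O)[C@H]2OC(=O)[C@@H](C)[C@@H]2CCOCc6ccc(OC)cc6
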